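The route rests on C1 of the tetralin: a benzylic methine on ring A, ortho to the C8 methoxy and para to the C6 methoxy group, bonded to C2 and to the guaiacyl ring. Both bonds are made from one aldehyde carbon. A Lewis acid closes ring B by intramolecular Hosomi–Sakurai attack of an allylsilane (C1–C2), and the benzylic oxygen then ionises so that guaiacol is captured para to its hydroxyl (C1–aryl); C2 and C1 are set relative to C3 in the same operation. The precursor is a ring A benzaldehyde whose ortho side chain carries the (S)-CH2OBn centre, set by auxiliary alkylation, and an (E)-allylsilane installed by cross-metathesis.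

Key step: step 11

Remark: tetralin numbering is used (C1 carries the guaiacyl ring, C2 and C3 the hydroxymethyl groups, C6 and C8 the methoxy groups, C7 the hydroxyl), and the target is the all-trans (1R,2S,3S) isomer. The precursor of step 11 is taken as the 5-(trimethylsilyl)pent-3-enyl compound, because only an allylsilane, with silicon on the carbon next to the alkene, can leave a vinyl group on C2. The guaiacyl phenol is benzylated before the periodate step because periodate oxidises free 2-methoxyphenols.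

Step 1
Reactants: 1 syringaldehyde (4-hydroxy-3,5-dimethoxybenzaldehyde)
Product: 2 4-(benzyloxy)-3,5-dimethoxybenzaldehyde
Conditions: BnBr, K2CO3, DMF, 60 °C
Reagents that add atoms: benzyl bromide, BrCc1ccccc1
Why: Williamson etherification of the acidic syringyl phenoxide installs a protecting group that should survive every step up to the final hydrogenolysis.

Step 2
Reactants: 2 4-(benzyloxy)-3,5-dimethoxybenzaldehyde
Product: 3 4-(benzyloxy)-2-bromo-3,5-dimethoxybenzaldehyde
Conditions: NBS, DMF, rt, dark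
Reagents that add atoms: N-bromosuccinimide, O=C1CCC(=O)N1Br
Why: Electrophilic aromatic bromination can only occur at C2 (identical with C6), which is ortho and para to the two methoxy groups, while the unactivated benzyl ring and, in the dark in a polar solvent, the benzylic CH2 are left alone.

Step 3
Reactants: 3 4-(benzyloxy)-2-bromo-3,5-dimethoxybenzaldehyde
Product: 4 [4-(benzyloxy)-2-bromo-3,5-dimethoxyphenyl]methanol
Conditions: NaBH4, MeOH/THF, 0 °C
Reagents that add atoms: none
Why: Borohydride reduction of an aryl aldehyde leaves the aryl bromide and the benzyl ether untouched.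

Step 4
Reactants: 4 [4-(benzyloxy)-2-bromo-3,5-dimethoxyphenyl]methanol
Product: 5 4-(benzyloxy)-2-bromo-3,5-dimethoxybenzyl bromide
Conditions: PBr3, CH2Cl2, 0 °C
Reagents that add atoms: phosphorus tribromide, BrP(Br)Br
Why: Bromide displaces the phosphite ester of the benzylic alcohol (SN2), and the ortho bromine tempers the lability of this electron-rich benzyl bromide.

Step 5
Reactants: 6 but-3-enoic acid; 7 (S)-4-benzyloxazolidin-2-one
Product: 10 (S)-4-benzyl-3-(but-3-enoyl)oxazolidin-2-one, via mixed pivalic anhydride 8 (not isolated), via lithium oxazolidinide 9 (not isolated)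
Conditions: 6, PivCl, Et3N, THF, −78 → 0 °C; then 9 (from 7, n-BuLi, THF, −78 °C), −78 → 0 °C; aq NH4Cl
Reagents that add atoms: none
Why: N-acylation of the lithiated Evans auxiliary by a mixed anhydride at low temperature is the standard way to this imide without drawing the double bond into conjugation.

Step 6
Reactants: 10 (S)-4-benzyl-3-(but-3-enoyl)oxazolidin-2-one; 5 4-(benzyloxy)-2-bromo-3,5-dimethoxybenzyl bromide
Product: 12 (4S)-4-benzyl-3-[(2S)-2-{[4-(benzyloxy)-2-bromo-3,5-dimethoxyphenyl]methyl}but-3-enoyl]oxazolidin-2-one, via sodium dienolate 11 (not isolated)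
Conditions: NaN(SiMe3)2, THF, −78 °C; then 5, −78 → −40 °C; aq NH4Cl
Reagents that add atoms: none
Why: In this Evans asymmetric alkylation the chelated Z-dienolate reacts at its α-carbon on the face away from the auxiliary benzyl group, which sets the (S) centre that becomes C3 and keeps the vinyl group out of conjugation, with the aryl bromide as a spectator.

Step 7
Reactants: 12 (4S)-4-benzyl-3-[(2S)-2-{[4-(benzyloxy)-2-bromo-3,5-dimethoxyphenyl]methyl}but-3-enoyl]oxazolidin-2-one
Product: 13 (2S)-2-{[4-(benzyloxy)-2-bromo-3,5-dimethoxyphenyl]methyl}but-3-en-1-ol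
Conditions: LiBH4, MeOH (1 equiv), Et2O, 0 °C
Reagents that add atoms: none
Why: Reductive cleavage of the imide by LiBH4 should release the primary alcohol and the auxiliary without touching the aryl bromide or the alkene and without epimerising the allylic centre.

Step 8
Reactants: 13 (2S)-2-{[4-(benzyloxy)-2-bromo-3,5-dimethoxyphenyl]methyl}but-3-en-1-ol
Product: 14 2-(benzyloxy)-5-[(2S)-2-[(benzyloxy)methyl]but-3-en-1-yl]-4-bromo-1,3-dimethoxybenzene
Conditions: NaH, BnBr, Bu4NI (cat.), THF/DMF, 0 °C → rt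
Reagents that add atoms: benzyl bromide, BrCc1ccccc1
Why: Williamson benzylation of a primary alkoxide caps the hydroxyl that would otherwise trap the C1 cation of step 11, and the stereocentre has no acidic hydrogen under these conditions.

Step 9
Reactants: 14 2-(benzyloxy)-5-[(2S)-2-[(benzyloxy)methyl]but-3-en-1-yl]-4-bromo-1,3-dimethoxybenzene; 15 allyltrimethylsilane
Product: 16 [(2E,4S)-5-[4-(benzyloxy)-2-bromo-3,5-dimethoxyphenyl]-4-[(benzyloxy)methyl]pent-2-en-1-yl]trimethylsilane
Conditions: 15 (5 equiv), second-generation Grubbs catalyst RuCl2(=CHPh)(PCy3)(H2IMes) (5 mol %), CH2Cl2, 40 °C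
Reagents that add atoms: none
Why: Olefin cross-metathesis of a monosubstituted, allylically branched alkene with excess allylsilane should favour the E-alkene, and any Z-isomer should converge in step 11, where the alkene geometry is erased.

Step 10
Reactants: 16 [(2E,4S)-5-[4-(benzyloxy)-2-bromo-3,5-dimethoxyphenyl]-4-[(benzyloxy)methyl]pent-2-en-1-yl]trimethylsilane
Product: 18 3-(benzyloxy)-6-[(2S,3E)-2-[(benzyloxy)methyl]-5-(trimethylsilyl)pent-3-en-1-yl]-2,4-dimethoxybenzaldehyde, via aryllithium 17 (not isolated)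
Conditions: n-BuLi, THF, −78 °C; then DMF, −78 → 0 °C; aq NH4Cl
Reagents that add atoms: N,N-dimethylformamide, CN(C)C=O
Why: Bromine–lithium exchange is fast at −78 °C and the aryllithium is formylated by DMF, while the benzyl ethers and the allylsilane are inert to n-BuLi at this temperature.

Step 11
Reactants: 18 3-(benzyloxy)-6-[(2S,3E)-2-[(benzyloxy)methyl]-5-(trimethylsilyl)pent-3-en-1-yl]-2,4-dimethoxybenzaldehyde; 19 guaiacol (2-methoxyphenol)
Product: 22 4-[(1R,2S,3S)-7-(benzyloxy)-3-[(benzyloxy)methyl]-6,8-dimethoxy-2-vinyl-1,2,3,4-tetrahydronaphthalen-1-yl]-2-methoxyphenol, via tetralyl difluoroborinate 20 (not isolated), via benzylic cation 21 (not isolated)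
Conditions: BF3·OEt2 (1.5 equiv), CH2Cl2, −78 °C; then 19 (5 equiv), −78 → −20 °C; aq NaHCO3
Reagents that add atoms: none
Why: BF3 activates the ring A aldehyde, the allylsilane attacks it through its γ-carbon (the alkene carbon bonded to the C3 stereocentre) with loss of Me3SiF, and the benzylic O–BF2 group of 20 then ionises to the C1 cation 21, stabilised by the C8 (ortho) and C6 (para) methoxy groups, which alkylates guaiacol. The closest known chemistry is the intramolecular Hosomi–Sakurai cyclisation onto aryl aldehydes combined with Lewis-acid Friedel–Crafts arylation of electron-rich benzylic alcohols, a pairing also known as a one-pot allylation/arylation of aldehydes. Ring B closes in the 6-exo-trig mode at the carbonyl carbon, with the allylsilane double bond exocyclic to the new ring, through a chair-like transition state. C2 is controlled by the preset C3 centre, since CH2OBn and the emerging vinyl group both lie pseudo-equatorial and so end up trans; C1 is controlled by C2, since guaiacol should approach the planar cation anti to the vinyl group, and the all-trans isomer is also the one expected if the arylation equilibrates. The step needs γ-attack of the allylsilane (secured by the β-silyl effect, which also rules out a seven-membered ring), C-alkylation of guaiacol para to its hydroxyl (the free OH is the stronger para director and O-alkylation is reversible under BF3), and capture of 21 faster than proton loss (secured by excess guaiacol at low temperature). Guaiacol is added only after the cyclisation so that it cannot condense with the free aldehyde.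

Step 12
Reactants: 22 4-[(1R,2S,3S)-7-(benzyloxy)-3-[(benzyloxy)methyl]-6,8-dimethoxy-2-vinyl-1,2,3,4-tetrahydronaphthalen-1-yl]-2-methoxyphenol
Product: 23 (1R,2S,3S)-7-(benzyloxy)-1-[4-(benzyloxy)-3-methoxyphenyl]-3-[(benzyloxy)methyl]-6,8-dimethoxy-2-vinyl-1,2,3,4-tetrahydronaphthalene
Conditions: BnBr, K2CO3, acetone, reflux
Reagents that add atoms: benzyl bromide, BrCc1ccccc1
Why: Williamson benzylation masks the guaiacyl phenol, which periodate would otherwise oxidise to an ortho-quinone in step 13, and the group leaves with the others in step 15.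

Step 13
Reactants: 23 (1R,2S,3S)-7-(benzyloxy)-1-[4-(benzyloxy)-3-methoxyphenyl]-3-[(benzyloxy)methyl]-6,8-dimethoxy-2-vinyl-1,2,3,4-tetrahydronaphthalene
Product: 25 (1R,2S,3S)-7-(benzyloxy)-1-[4-(benzyloxy)-3-methoxyphenyl]-3-[(benzyloxy)methyl]-6,8-dimethoxy-1,2,3,4-tetrahydronaphthalene-2-carbaldehyde, via vicinal diol 24 (not isolated)
Conditions: OsO4 (2 mol %), NaIO4 (4 equiv), 2,6-lutidine, dioxane/H2O (3:1), rt
Reagents that add atoms: osmium tetroxide, O=[Os](=O)(=O)=O (delivers the aldehyde oxygen and is regenerated by sodium periodate, [Na+].[O-]I(=O)(=O)=O)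
Why: In this Lemieux–Johnson oxidation OsO4 dihydroxylates the only alkene and NaIO4 cleaves the diol to the C2 aldehyde, 2,6-lutidine limits over-oxidation, and any epimerisation at C2 should return the more stable all-trans isomer.

Step 14
Reactants: 25 (1R,2S,3S)-7-(benzyloxy)-1-[4-(benzyloxy)-3-methoxyphenyl]-3-[(benzyloxy)methyl]-6,8-dimethoxy-1,2,3,4-tetrahydronaphthalene-2-carbaldehyde
Product: 26 [(1R,2S,3S)-7-(benzyloxy)-1-[4-(benzyloxy)-3-methoxyphenyl]-3-[(benzyloxy)methyl]-6,8-dimethoxy-1,2,3,4-tetrahydronaphthalen-2-yl]methanol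
Conditions: NaBH4, MeOH/THF, 0 °C (crude 25)
Reagents that add atoms: none
Why: Borohydride reduction of the crude aldehyde gives the C2 hydroxymethyl group and keeps the handling of the epimerisable aldehyde short.

Step 15
Reactants: 26 [(1R,2S,3S)-7-(benzyloxy)-1-[4-(benzyloxy)-3-methoxyphenyl]-3-[(benzyloxy)methyl]-6,8-dimethoxy-1,2,3,4-tetrahydronaphthalen-2-yl]methanol
Product: 27 4-[(1R,2S,3S)-7-hydroxy-2,3-bis(hydroxymethyl)-6,8-dimethoxy-1,2,3,4-tetrahydronaphthalen-1-yl]-2-methoxyphenol (target)
Conditions: H2 (1 atm), Pd/C (10 wt %), MeOH/EtOAc, rt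
Reagents that add atoms: none
Why: Hydrogenolysis over Pd/C removes the two aryl benzyl ethers and the alkyl benzyl ether, and the target has no other reducible group, the diarylmethine C1–aryl bonds being stable.

Compound list

1 | syringaldehyde | COc1cc(C=O)cc(OC)c1O | starting material
2 | 4-(benzyloxy)-3,5-dimethoxybenzaldehyde | COc1cc(C=O)cc(OC)c1OCc1ccccc1 | intermediate
3 | 4-(benzyloxy)-2-bromo-3,5-dimethoxybenzaldehyde | COc1cc(C=O)c(Br)c(OC)c1OCc1ccccc1 | intermediate
4 | [4-(benzyloxy)-2-bromo-3,5-dimethoxyphenyl]methanol | COc1cc(CO)c(Br)c(OC)c1OCc1ccccc1 | intermediate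
5 | 4-(benzyloxy)-2-bromo-3,5-dimethoxybenzyl bromide | COc1cc(CBr)c(Br)c(OC)c1OCc1ccccc1 | intermediate
6 | but-3-enoic acid | C=CCC(=O)O | starting material
7 | (S)-4-benzyloxazolidin-2-one | O=C1N[C@@H](Cc2ccccc2)CO1 | starting material
8 | but-3-enoic pivalic anhydride | C=CCC(=O)OC(=O)C(C)(C)C | intermediate (not isolated)
9 | lithium (S)-4-benzyl-2-oxooxazolidin-3-ide | [Li+].O=C1[N-][C@@H](Cc2ccccc2)CO1 | intermediate (not isolated)
10 | (S)-4-benzyl-3-(but-3-enoyl)oxazolidin-2-one | C=CCC(=O)N1[C@@H](Cc2ccccc2)COC1=O | intermediate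
11 | sodium (1Z)-1-[(4S)-4-benzyl-2-oxooxazolidin-3-yl]buta-1,3-dien-1-olate | [Na+].[O-]/C(=C\C=C)N1[C@@H](Cc2ccccc2)COC1=O | intermediate (not isolated)
12 | (4S)-4-benzyl-3-[(2S)-2-{[4-(benzyloxy)-2-bromo-3,5-dimethoxyphenyl]methyl}but-3-enoyl]oxazolidin-2-one | C=C[C@H](Cc1cc(OC)c(OCc2ccccc2)c(OC)c1Br)C(=O)N1[C@@H](Cc2ccccc2)COC1=O | intermediate
13 | (2S)-2-{[4-(benzyloxy)-2-bromo-3,5-dimethoxyphenyl]methyl}but-3-en-1-ol | C=C[C@H](Cc1cc(OC)c(OCc2ccccc2)c(OC)c1Br)CO | intermediate
14 | 2-(benzyloxy)-5-[(2S)-2-[(benzyloxy)methyl]but-3-en-1-yl]-4-bromo-1,3-dimethoxybenzene | C=C[C@H](Cc1cc(OC)c(OCc2ccccc2)c(OC)c1Br)COCc1ccccc1 | intermediate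
15 | allyltrimethylsilane | C=CC[Si](C)(C)C | starting material
16 | [(2E,4S)-5-[4-(benzyloxy)-2-bromo-3,5-dimethoxyphenyl]-4-[(benzyloxy)methyl]pent-2-en-1-yl]trimethylsilane | C[Si](C)(C)C/C=C/[C@H](Cc1cc(OC)c(OCc2ccccc2)c(OC)c1Br)COCc1ccccc1 | intermediate
17 | aryllithium from 16 (lithium in place of bromine, otherwise unchanged) | C[Si](C)(C)C/C=C/[C@H](Cc1cc(OC)c(OCc2ccccc2)c(OC)c1[Li])COCc1ccccc1 | intermediate (not isolated)
18 | 3-(benzyloxy)-6-[(2S,3E)-2-[(benzyloxy)methyl]-5-(trimethylsilyl)pent-3-en-1-yl]-2,4-dimethoxybenzaldehyde | C[Si](C)(C)C/C=C/[C@H](Cc1cc(OC)c(OCc2ccccc2)c(OC)c1C=O)COCc1ccccc1 | intermediate (precursor of the key step)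
19 | guaiacol | COc1ccccc1O | starting material
20 | difluoroboryl ether of (2R,3S)-7-(benzyloxy)-3-[(benzyloxy)methyl]-6,8-dimethoxy-2-vinyl-1,2,3,4-tetrahydronaphthalen-1-ol (C1 epimers; same spatial arrangement at C2 and C3 as in 22, the C2 descriptor differs only through CIP priorities) | C=C[C@H]1C(OB(F)F)c2c(OC)c(OCc3ccccc3)c(OC)cc2C[C@@H]1COCc1ccccc1 | intermediate (not isolated)
21 | C1 benzylic cation from 20 (C2 and C3 unchanged) | C=C[C@H]1[CH+]c2c(OC)c(OCc3ccccc3)c(OC)cc2C[C@@H]1COCc1ccccc1 | intermediate (not isolated)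
22 | 4-[(1R,2S,3S)-7-(benzyloxy)-3-[(benzyloxy)methyl]-6,8-dimethoxy-2-vinyl-1,2,3,4-tetrahydronaphthalen-1-yl]-2-methoxyphenol | COc1cc([C@@H]2c3c(cc(OC)c(OCc4ccccc4)c3OC)C[C@H](COCc3ccccc3)[C@H]2C=C)ccc1O | intermediate (product of the key step)
23 | (1R,2S,3S)-7-(benzyloxy)-1-[4-(benzyloxy)-3-methoxyphenyl]-3-[(benzyloxy)methyl]-6,8-dimethoxy-2-vinyl-1,2,3,4-tetrahydronaphthalene | COc1cc([C@@H]2c3c(cc(OC)c(OCc4ccccc4)c3OC)C[C@H](COCc3ccccc3)[C@H]2C=C)ccc1OCc1ccccc1 | intermediate
24 | 1-[(1R,2S,3S)-7-(benzyloxy)-1-[4-(benzyloxy)-3-methoxyphenyl]-3-[(benzyloxy)methyl]-6,8-dimethoxy-1,2,3,4-tetrahydronaphthalen-2-yl]ethane-1,2-diol (carbinol epimers) | COc1cc([C@@H]2c3c(cc(OC)c(OCc4ccccc4)c3OC)C[C@H](COCc3ccccc3)[C@H]2C(O)CO)ccc1OCc1ccccc1 | intermediate (not isolated)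
25 | (1R,2S,3S)-7-(benzyloxy)-1-[4-(benzyloxy)-3-methoxyphenyl]-3-[(benzyloxy)methyl]-6,8-dimethoxy-1,2,3,4-tetrahydronaphthalene-2-carbaldehyde | COc1cc([C@@H]2c3c(cc(OC)c(OCc4ccccc4)c3OC)C[C@H](COCc3ccccc3)[C@H]2C=O)ccc1OCc1ccccc1 | intermediate
26 | [(1R,2S,3S)-7-(benzyloxy)-1-[4-(benzyloxy)-3-methoxyphenyl]-3-[(benzyloxy)methyl]-6,8-dimethoxy-1,2,3,4-tetrahydronaphthalen-2-yl]methanol | COc1cc([C@@H]2c3c(cc(OC)c(OCc4ccccc4)c3OC)C[C@H](COCc3ccccc3)[C@H]2CO)ccc1OCc1ccccc1 | intermediate
27 | 4-[(1R,2S,3S)-7-hydroxy-2,3-bis(hydroxymethyl)-6,8-dimethoxy-1,2,3,4-tetrahydronaphthalen-1-yl]-2-methoxyphenol | COc1cc([C@@H]2c3c(cc(OC)c(O)c3OC)C[C@H](CO)[C@H]2CO)ccc1O | target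

Total step count: 15. Longest linear sequence: 14 steps (steps 1–4, then 6–15).

Steps most likely to fail

Step 11. Control of the arylation may be incomplete: guaiacol may attack ortho to its hydroxyl or para to its methoxy group, or on the face of C1 cis to the vinyl group. The C1 cation may also lose a proton toward C2 before it is captured, and a benzyl group may be transferred to guaiacol. The fallback keeps the same two bonds at C1 but makes them in the reverse order, with the aryl position fixed by a halide. It sets out from 18. Addition of [4-(benzyloxy)-3-methoxyphenyl]magnesium bromide F1 (from commercial 1-(benzyloxy)-4-bromo-2-methoxybenzene and Mg in THF) at −78 → 0 °C should give [3-(benzyloxy)-6-[(2S,3E)-2-[(benzyloxy)methyl]-5-(trimethylsilyl)pent-3-en-1-yl]-2,4-dimethoxyphenyl][4-(benzyloxy)-3-methoxyphenyl]methanol F2 as a mixture of carbinol epimers. BF3·OEt2 in CH2Cl2 at −78 °C then ionises F2 to a diarylmethyl cation, which the allylsilane captures intramolecularly through a chair with aryl, vinyl and CH2OBn groups all equatorial. This should give 23 directly, so the route is rejoined at 23 and step 12 falls away.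

Step 6. The dienolate may be alkylated at its γ-carbon, or proton transfer may draw the double bond into conjugation and erase the new stereocentre; the ortho-substituted benzylic bromide may also react slowly. The fallback uses a saturated enolate and unveils the vinyl group afterwards. It sets out from 7 and 5. 4-(Phenylselanyl)butanoic acid F3 (from γ-butyrolactone and sodium benzeneselenolate, DMF, 120 °C) is coupled to 7 through its pivalic mixed anhydride (PivCl, Et3N, LiCl, THF) to give (S)-4-benzyl-3-[4-(phenylselanyl)butanoyl]oxazolidin-2-one F4. Its sodium enolate (NaN(SiMe3)2, THF, −78 °C) is alkylated by 5 under the same facial control to give (4S)-4-benzyl-3-[(2S)-2-{[4-(benzyloxy)-2-bromo-3,5-dimethoxyphenyl]methyl}-4-(phenylselanyl)butanoyl]oxazolidin-2-one F5. LiBH4 then gives (2S)-2-{[4-(benzyloxy)-2-bromo-3,5-dimethoxyphenyl]methyl}-4-(phenylselanyl)butan-1-ol F6. Oxidation with H2O2 (THF, 0 °C → rt) and syn-elimination of the selenoxide should give the terminal alkene, which is 13, where the route is rejoined.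

Step 9. Cross-metathesis at the allylically branched alkene may be slow or incomplete, ruthenium hydride species may move the double bond, or the E/Z outcome may be poor. The fallback builds the allylsilane by olefination and cross-coupling and sets out from 14. Lemieux–Johnson cleavage (OsO4, NaIO4, 2,6-lutidine, dioxane/H2O) should give (2R)-3-(benzyloxy)-2-{[4-(benzyloxy)-2-bromo-3,5-dimethoxyphenyl]methyl}propanal F7. Takai olefination (CHI3, CrCl2, THF, 0 °C), which is non-basic and E-selective, should give 2-(benzyloxy)-5-[(2S,3E)-2-[(benzyloxy)methyl]-4-iodobut-3-en-1-yl]-4-bromo-1,3-dimethoxybenzene F8. Kumada coupling with Me3SiCH2MgCl and catalytic Pd(PPh3)4 (THF, rt) should then give 16, where the route is rejoined; the alkenyl iodide should react well before the hindered, electron-rich aryl bromide.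

Further compounds

F1 | step 11 | [4-(benzyloxy)-3-methoxyphenyl]magnesium bromide | COc1cc([Mg]Br)ccc1OCc1ccccc1
F2 | step 11 | [3-(benzyloxy)-6-[(2S,3E)-2-[(benzyloxy)methyl]-5-(trimethylsilyl)pent-3-en-1-yl]-2,4-dimethoxyphenyl][4-(benzyloxy)-3-methoxyphenyl]methanol (carbinol epimers) | COc1cc(C(O)c2c(OC)c(OCc3ccccc3)c(OC)cc2C[C@H](COCc2ccccc2)/C=C/C[Si](C)(C)C)ccc1OCc1ccccc1
F3 | step 6 | 4-(phenylselanyl)butanoic acid | OC(=O)CCC[Se]c1ccccc1
F4 | step 6 | (S)-4-benzyl-3-[4-(phenylselanyl)butanoyl]oxazolidin-2-one | O=C(CCC[Se]c1ccccc1)N1[C@@H](Cc2ccccc2)COC1=O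
F5 | step 6 | (4S)-4-benzyl-3-[(2S)-2-{[4-(benzyloxy)-2-bromo-3,5-dimethoxyphenyl]methyl}-4-(phenylselanyl)butanoyl]oxazolidin-2-one | O=C([C@@H](Cc1cc(OC)c(OCc2ccccc2)c(OC)c1Br)CC[Se]c1ccccc1)N1[C@@H](Cc2ccccc2)COC1=O
F6 | step 6 | (2S)-2-{[4-(benzyloxy)-2-bromo-3,5-dimethoxyphenyl]methyl}-4-(phenylselanyl)butan-1-ol | OC[C@@H](Cc1cc(OC)c(OCc2ccccc2)c(OC)c1Br)CC[Se]c1ccccc1
F7 | step 9 | (2R)-3-(benzyloxy)-2-{[4-(benzyloxy)-2-bromo-3,5-dimethoxyphenyl]methyl}propanal | O=C[C@H](Cc1cc(OC)c(OCc2ccccc2)c(OC)c1Br)COCc1ccccc1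
F8 | step 9 | 2-(benzyloxy)-5-[(2S,3E)-2-[(benzyloxy)methyl]-4-iodobut-3-en-1-yl]-4-bromo-1,3-dimethoxybenzene | I/C=C/[C@H](Cc1cc(OC)c(OCc2ccccc2)c(OC)c1Br)COCc1ccccc1
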